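The synthesis builds the central benzene ring (C3a', C4', C5', C6', C7', C7a') by cycloaddition instead of functionalising a preformed arene. That ring is a resorcinol, oxygenated at C6' and C7a', with C3 of ring A on C4' and C3' on C3a'. This is the pattern that a 1,1,3-trioxygenated butadiene and an alkynyl ketone produce. In one operation the Diels–Alder/aromatisation forms C4'–C5' and C3a'–C7a', fixes all four substituents and unveils the C7a' phenol next to the C3' ketone, ready for ring B. The precursor is an ynone: enantiopure trans ring A (C5 bromide as stilbene handle) carrying a 3,5-dimethoxybenzoylethynyl group on C3.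

Key step: step 12

Numbering: ring A is O1, C2, C3, C3a, C4 to C7, C7a (stilbene on C5); ring B is the primed set; C3 is bonded to C4'; the target is 2S,3S,2'S,3'S (both rings trans) with an E olefin.

Assumption: phthalimido-carboxylate dirhodium catalysts of the S series are taken to give cis-dihydrobenzofurans of 2R configuration from both aryldiazoacetates and diaryldiazomethanes; ring A is later corrected at C3 and ring B at C2', so the two insertions need opposite catalyst antipodes, and if a first run shows the reverse sense only the antipode (both are sold) is exchanged.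

Step 1
Reactants: 1 2-hydroxyphenylacetic acid
Product: 2 methyl 2-(2-hydroxyphenyl)acetate
Conditions: MeOH, H2SO4 (cat.), reflux
Reagents that add atoms: methanol, CO
Why: Fischer esterification; any benzofuran-2(3H)-one formed by lactonisation is reopened by methanol under the same acid catalysis.

Step 2
Reactants: 2 methyl 2-(2-hydroxyphenyl)acetate
Product: 3 methyl 2-(5-bromo-2-hydroxyphenyl)acetate
Conditions: NBS (1.0 equiv), MeCN, 0 °C to rt, dark
Reagents that add atoms: N-bromosuccinimide, O=C1CCC(=O)N1Br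
Why: Electrophilic aromatic bromination directed by the free phenol to its open para position, the future C5 of ring A, done before any more electron-rich anisyl ring is present.

Step 3
Reactants: 3 methyl 2-(5-bromo-2-hydroxyphenyl)acetate; 4 4-methoxybenzyl chloride
Product: 5 methyl 2-[5-bromo-2-(4-methoxybenzyloxy)phenyl]acetate
Conditions: K2CO3, DMF, 50 °C
Reagents that add atoms: none
Why: Williamson ether synthesis of the phenoxide with a reactive benzylic chloride, which brings in C2 and its aryl group.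

Step 4
Reactants: 5 methyl 2-[5-bromo-2-(4-methoxybenzyloxy)phenyl]acetate
Product: 6 methyl 2-[5-bromo-2-(4-methoxybenzyloxy)phenyl]-2-diazoacetate
Conditions: 4-acetamidobenzenesulfonyl azide, DBU, MeCN, 0 °C to rt
Reagents that add atoms: 4-acetamidobenzenesulfonyl azide, CC(=O)Nc1ccc(cc1)S(=O)(=O)N=[N+]=[N-]
Why: Regitz diazo transfer to the arylacetate enolate, the standard entry to aryldiazoacetates.

Step 5
Reactants: 6 methyl 2-[5-bromo-2-(4-methoxybenzyloxy)phenyl]-2-diazoacetate
Product: 7 methyl (2S,3R)-5-bromo-2-(4-methoxyphenyl)-2,3-dihydro-1-benzofuran-3-carboxylate (cis)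
Conditions: Rh2(R-PTTL)4 (1 mol %; PTTL = N-phthaloyl-tert-leucinate), toluene, −78 to −60 °C
Reagents that add atoms: none
Why: Intramolecular 1,5 C–H insertion of a donor/acceptor rhodium carbene into the benzylic ether CH2, a reaction known to give cis-2-aryl-3-carboxylates; the chiral carboxylate ligands choose the enantiotopic hydrogen and the carbene face, which sets C2 as S, while C3 arrives as R and is corrected in step 6.

Step 6
Reactants: 7 methyl (2S,3R)-5-bromo-2-(4-methoxyphenyl)-2,3-dihydro-1-benzofuran-3-carboxylate (cis)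
Product: 8 methyl (2S,3S)-5-bromo-2-(4-methoxyphenyl)-2,3-dihydro-1-benzofuran-3-carboxylate (trans)
Conditions: NaOMe (0.3 equiv), MeOH/THF, rt
Reagents that add atoms: none
Why: Base-mediated epimerisation through the ester enolate moves C3 to the thermodynamic trans (S) configuration and leaves C2 untouched, because ring opening would be the reverse of a disfavoured 5-endo-trig closure; the solid ester also offers a point for enrichment by recrystallisation.

Step 7
Reactants: 8 methyl (2S,3S)-5-bromo-2-(4-methoxyphenyl)-2,3-dihydro-1-benzofuran-3-carboxylate (trans)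
Product: 10 (2S,3S)-5-bromo-3-ethynyl-2-(4-methoxyphenyl)-2,3-dihydro-1-benzofuran (trans), via aldehyde 9 (not isolated)
Conditions: i-Bu2AlH (1.1 equiv), CH2Cl2, −78 °C; MeOH; K2CO3, dimethyl (1-diazo-2-oxopropyl)phosphonate, −78 °C to rt; aq potassium sodium tartrate
Reagents that add atoms: dimethyl (1-diazo-2-oxopropyl)phosphonate, CC(=O)C(=[N+]=[N-])P(=O)(OC)OC
Why: Partial ester reduction followed in the same flask by Ohira–Bestmann (Seyferth–Gilbert) homologation avoids isolating the enolisable aldehyde 9, whose C3 can only equilibrate towards the wanted trans isomer.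

Step 8
Reactants: 10 (2S,3S)-5-bromo-3-ethynyl-2-(4-methoxyphenyl)-2,3-dihydro-1-benzofuran; 11 3,5-dimethoxybenzaldehyde
Product: 13 3-[(2S,3S)-5-bromo-2-(4-methoxyphenyl)-2,3-dihydro-1-benzofuran-3-yl]-1-(3,5-dimethoxyphenyl)prop-2-yn-1-ol (both carbinol epimers), via magnesium acetylide 12 (not isolated)
Conditions: EtMgBr, THF, 0 °C to rt; 11, 0 °C; aq NH4Cl
Reagents that add atoms: none
Why: A Grignard base deprotonates the terminal alkyne without bromine–metal exchange and without touching C3–H, and the acetylide adds 1,2 to the aldehyde; the unselective carbinol centre is erased in step 9.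

Step 9
Reactants: 13 3-[(2S,3S)-5-bromo-2-(4-methoxyphenyl)-2,3-dihydro-1-benzofuran-3-yl]-1-(3,5-dimethoxyphenyl)prop-2-yn-1-ol
Product: 14 3-[(2S,3S)-5-bromo-2-(4-methoxyphenyl)-2,3-dihydro-1-benzofuran-3-yl]-1-(3,5-dimethoxyphenyl)prop-2-yn-1-one
Conditions: activated MnO2, CH2Cl2, rt; filter, use without chromatography
Reagents that add atoms: none
Why: Neutral heterogeneous MnO2 oxidation of a benzylic and propargylic alcohol gives the ynone without exposing the acidic C3–H to any base.

Step 10
Reactants: 15 methyl acetoacetate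
Product: 16 methyl (E)-3-methoxybut-2-enoate
Conditions: HC(OMe)3, H2SO4 (cat.), MeOH, rt to 50 °C; distil
Reagents that add atoms: trimethyl orthoformate, COC(OC)OC
Why: Acid-catalysed ketalisation by the orthoester and loss of methanol give the conjugated E enol ether, the usual O-methylation of a beta-keto ester.

Step 11
Reactants: 16 methyl (E)-3-methoxybut-2-enoate
Product: 18 (E)-1,3-dimethoxy-1-(trimethylsilyloxy)buta-1,3-diene, via lithium dienolate 17 (not isolated)
Conditions: LiN(i-Pr)2, THF, −78 °C; Me3SiCl, −78 °C to rt; distil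
Reagents that add atoms: chlorotrimethylsilane, C[Si](C)(C)Cl
Why: Kinetic gamma-deprotonation and O-silylation of the dienolate is the standard silyl ketene acetal synthesis of this diene, and its C1=C2 geometry has no bearing on the later aromatic product.

Step 12
Reactants: 14 3-[(2S,3S)-5-bromo-2-(4-methoxyphenyl)-2,3-dihydro-1-benzofuran-3-yl]-1-(3,5-dimethoxyphenyl)prop-2-yn-1-one; 18 (E)-1,3-dimethoxy-1-(trimethylsilyloxy)buta-1,3-diene
Product: 21 {2-[(2S,3S)-5-bromo-2-(4-methoxyphenyl)-2,3-dihydro-1-benzofuran-3-yl]-6-hydroxy-4-methoxyphenyl}(3,5-dimethoxyphenyl)methanone, via cyclohexadiene adduct 19 (not isolated), via aryl silyl ether 20 (not isolated)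
Conditions: 18 (3 equiv), toluene, 110 °C, sealed tube, Ar; then 1 M HCl, THF, rt
Reagents that add atoms: none
Why: The electron-rich CH2 terminus of 18 attacks the ynone beta-carbon while the ketene acetal carbon bonds to the alpha-carbon in a strongly polarised, asynchronous [4+2] cycloaddition giving 1,4-cyclohexadiene 19, whose mixed ketal loses methanol by 1,4-elimination to give arene 20, and the labile silyl ether falls off in the mild acidic work-up. The closest known reaction type is the Diels–Alder/aromatisation of 1,1,3-trioxygenated butadienes with alkynyl ketones and alkynoates to resorcinol derivatives. The single new ring, the central benzene, is closed intermolecularly by the cycloaddition itself, with C4'–C5' leading and C3a'–C7a' completing the six-membered ring. No lasting stereocentre is made, since the ketal carbon of 19 vanishes on aromatisation, and C2 and C3 are spectators under neutral thermal conditions, trans being the thermodynamic arrangement in any case. The selectivity required is regiochemical and is secured by pairing the largest HOMO coefficient of the diene (CH2) with the largest LUMO coefficient of the aroylalkyne (beta-carbon), which places ring A on C4', the aroyl group on C3a', the phenol on C7a' and the methyl ether on C6'. No other electron-poor pi bond competes, and the excess of 18 makes up for its consumption by the liberated methanol.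

Step 13
Reactants: 21 {2-[(2S,3S)-5-bromo-2-(4-methoxyphenyl)-2,3-dihydro-1-benzofuran-3-yl]-6-hydroxy-4-methoxyphenyl}(3,5-dimethoxyphenyl)methanone; 4 4-methoxybenzyl chloride
Product: 22 {2-[(2S,3S)-5-bromo-2-(4-methoxyphenyl)-2,3-dihydro-1-benzofuran-3-yl]-4-methoxy-6-(4-methoxybenzyloxy)phenyl}(3,5-dimethoxyphenyl)methanone
Conditions: Cs2CO3, DMF, 60 °C
Reagents that add atoms: none
Why: Williamson etherification in which Cs2CO3 in DMF breaks the hydrogen bond of the ortho-hydroxy ketone and the benzylic chloride delivers C2' with its aryl group.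

Step 14
Reactants: 22 {2-[(2S,3S)-5-bromo-2-(4-methoxyphenyl)-2,3-dihydro-1-benzofuran-3-yl]-4-methoxy-6-(4-methoxybenzyloxy)phenyl}(3,5-dimethoxyphenyl)methanone
Product: 23 hydrazone of 22 (C=N isomers)
Conditions: N2H4·H2O (20 equiv), AcOH (cat.), n-BuOH, 120 °C, sealed tube
Reagents that add atoms: hydrazine hydrate, NN.O
Why: Acid-catalysed hydrazone formation driven by a large excess of hydrazine; the forcing temperature is tolerable because the substrate holds only aryl ethers and an aryl bromide and still has no olefin that diimide could reduce.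

Step 15
Reactants: 23 hydrazone of 22
Product: 25 (2S,3S)-5-bromo-3-[(2R,3S)-3-(3,5-dimethoxyphenyl)-6-methoxy-2-(4-methoxyphenyl)-2,3-dihydro-1-benzofuran-4-yl]-2-(4-methoxyphenyl)-2,3-dihydro-1-benzofuran (ring B cis), via diaryldiazomethane 24 (not isolated)
Conditions: MnO2, CH2Cl2, rt, filter through Celite; Rh2(S-PTAD)4 (1 mol %; PTAD = (1-adamantyl)(phthalimido)acetate), CH2Cl2, 0 °C to rt
Reagents that add atoms: none
Why: MnO2 dehydrogenates the hydrazone to the hindered, azine-resistant diazo compound 24, whose donor/donor rhodium carbene undergoes the known intramolecular 1,5 C–H insertion into the 4-methoxybenzylic CH2 to give a cis-2,3-diaryl-2,3-dihydrobenzofuran; the chiral carboxylate pocket fixes C3' as S, the cis-selective C–C bond formation makes C2' R, and the competing ring A C2–H is held away from the carbene because allylic-type strain turns C3–H towards C3'.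

Step 16
Reactants: 25 ring B cis bromide (2S,3S,2'R,3'S)
Product: 26 (2S,3S)-5-bromo-3-[(2S,3S)-3-(3,5-dimethoxyphenyl)-6-methoxy-2-(4-methoxyphenyl)-2,3-dihydro-1-benzofuran-4-yl]-2-(4-methoxyphenyl)-2,3-dihydro-1-benzofuran (both rings trans)
Conditions: CF3CO2H, CH2Cl2, 0 °C to rt, short contact
Reagents that add atoms: none
Why: Acid-catalysed cis-to-trans equilibration known for 2-(4-alkoxyphenyl)-3-aryl-2,3-dihydrobenzofurans, in which reversible heterolysis of C2'–O1' to the 4-methoxybenzylic cation and fast five-membered reclosure invert C2' to S; C3' is untouched, any trans isomer already present converges, and the already trans ring A returns to itself.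

Step 17
Reactants: 11 3,5-dimethoxybenzaldehyde
Product: 27 3,5-dimethoxystyrene
Conditions: MePPh3Br, KOt-Bu, THF, 0 °C to rt
Reagents that add atoms: methyltriphenylphosphonium bromide, C[P+](c1ccccc1)(c1ccccc1)c1ccccc1.[Br-]
Why: Wittig methylenation of an aromatic aldehyde.

Step 18
Reactants: 26 all-trans bromide (2S,3S,2'S,3'S); 27 3,5-dimethoxystyrene
Product: 28 heptamethyl ether of trans-diptoindonesin B (2S,3S,2'S,3'S; E)
Conditions: Pd(OAc)2 (5 mol %), P(o-tol)3, Et3N, DMF, 100 °C
Reagents that add atoms: none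
Why: Mizoroki–Heck reaction of the C5 aryl bromide with a terminal styrene at zerovalent palladium, where syn insertion and syn beta-hydride elimination give the E stilbene.

Step 19
Reactants: 28 heptamethyl ether of trans-diptoindonesin B
Product: 29 trans-diptoindonesin B
Conditions: BBr3 (14 equiv), CH2Cl2, −78 °C to rt; ice-water
Reagents that add atoms: none
Why: Lewis-acid cleavage of all seven aryl methyl ethers with BBr3 is the customary last step for permethylated oligostilbenes, and any transient opening of the benzylic C2–O1 or C2'–O1' bond recloses to the thermodynamic trans ring on the fixed C3 or C3', so no stereocentre is lost.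

Compound list
1 | 2-hydroxyphenylacetic acid | O=C(O)Cc1ccccc1O | starting material
2 | methyl 2-(2-hydroxyphenyl)acetate | COC(=O)Cc1ccccc1O | intermediate
3 | methyl 2-(5-bromo-2-hydroxyphenyl)acetate | COC(=O)Cc1cc(Br)ccc1O | intermediate
4 | 4-methoxybenzyl chloride | COc1ccc(CCl)cc1 | starting material
5 | methyl 2-[5-bromo-2-(4-methoxybenzyloxy)phenyl]acetate | COC(=O)Cc1cc(Br)ccc1OCc1ccc(OC)cc1 | intermediate
6 | methyl 2-[5-bromo-2-(4-methoxybenzyloxy)phenyl]-2-diazoacetate | COC(=O)C(=[N+]=[N-])c1cc(Br)ccc1OCc1ccc(OC)cc1 | intermediate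
7 | methyl (2S,3R)-5-bromo-2-(4-methoxyphenyl)-2,3-dihydro-1-benzofuran-3-carboxylate (cis) | COc1ccc([C@H]2Oc3ccc(Br)cc3[C@H]2C(=O)OC)cc1 | intermediate
8 | methyl (2S,3S)-5-bromo-2-(4-methoxyphenyl)-2,3-dihydro-1-benzofuran-3-carboxylate (trans) | COc1ccc([C@H]2Oc3ccc(Br)cc3[C@@H]2C(=O)OC)cc1 | intermediate
9 | (2S,3S)-5-bromo-2-(4-methoxyphenyl)-2,3-dihydro-1-benzofuran-3-carbaldehyde (trans, not isolated) | COc1ccc([C@H]2Oc3ccc(Br)cc3[C@@H]2C=O)cc1 | intermediate
10 | (2S,3S)-5-bromo-3-ethynyl-2-(4-methoxyphenyl)-2,3-dihydro-1-benzofuran (trans) | COc1ccc([C@H]2Oc3ccc(Br)cc3[C@@H]2C#C)cc1 | intermediate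
11 | 3,5-dimethoxybenzaldehyde | COc1cc(C=O)cc(OC)c1 | starting material
12 | bromomagnesium acetylide of 10 (not isolated) | COc1ccc([C@H]2Oc3ccc(Br)cc3[C@@H]2C#C[Mg]Br)cc1 | intermediate
13 | 3-[(2S,3S)-5-bromo-2-(4-methoxyphenyl)-2,3-dihydro-1-benzofuran-3-yl]-1-(3,5-dimethoxyphenyl)prop-2-yn-1-ol (carbinol epimers) | COc1ccc([C@H]2Oc3ccc(Br)cc3[C@@H]2C#CC(O)c2cc(OC)cc(OC)c2)cc1 | intermediate
14 | 3-[(2S,3S)-5-bromo-2-(4-methoxyphenyl)-2,3-dihydro-1-benzofuran-3-yl]-1-(3,5-dimethoxyphenyl)prop-2-yn-1-one | COc1ccc([C@H]2Oc3ccc(Br)cc3[C@@H]2C#CC(=O)c2cc(OC)cc(OC)c2)cc1 | intermediate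
15 | methyl acetoacetate | COC(=O)CC(C)=O | starting material
16 | methyl (E)-3-methoxybut-2-enoate | COC(=O)/C=C(/OC)C | intermediate
17 | lithium dienolate of 16 (not isolated) | [Li+].C=C(OC)/C=C(\OC)[O-] | intermediate
18 | (E)-1,3-dimethoxy-1-(trimethylsilyloxy)buta-1,3-diene | C=C(OC)/C=C(\OC)O[Si](C)(C)C | intermediate
19 | {2-[(2S,3S)-5-bromo-2-(4-methoxyphenyl)-2,3-dihydro-1-benzofuran-3-yl]-4,6-dimethoxy-6-(trimethylsilyloxy)cyclohexa-1,4-dien-1-yl}(3,5-dimethoxyphenyl)methanone (ketal carbon unassigned, not isolated) | COc1ccc([C@H]2Oc3ccc(Br)cc3[C@@H]2C2=C(C(=O)c3cc(OC)cc(OC)c3)C(OC)(O[Si](C)(C)C)C=C(OC)C2)cc1 | intermediate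
20 | trimethylsilyl ether of 21 (not isolated) | COc1ccc([C@H]2Oc3ccc(Br)cc3[C@@H]2c2cc(OC)cc(O[Si](C)(C)C)c2C(=O)c2cc(OC)cc(OC)c2)cc1 | intermediate
21 | {2-[(2S,3S)-5-bromo-2-(4-methoxyphenyl)-2,3-dihydro-1-benzofuran-3-yl]-6-hydroxy-4-methoxyphenyl}(3,5-dimethoxyphenyl)methanone | COc1ccc([C@H]2Oc3ccc(Br)cc3[C@@H]2c2cc(OC)cc(O)c2C(=O)c2cc(OC)cc(OC)c2)cc1 | intermediate
22 | 4-methoxybenzyl ether of 21 | COc1ccc([C@H]2Oc3ccc(Br)cc3[C@@H]2c2cc(OC)cc(OCc3ccc(OC)cc3)c2C(=O)c2cc(OC)cc(OC)c2)cc1 | intermediate
23 | hydrazone of 22 (C=N isomers) | COc1ccc([C@H]2Oc3ccc(Br)cc3[C@@H]2c2cc(OC)cc(OCc3ccc(OC)cc3)c2C(=NN)c2cc(OC)cc(OC)c2)cc1 | intermediate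
24 | diaryldiazomethane from 23 (not isolated) | COc1ccc([C@H]2Oc3ccc(Br)cc3[C@@H]2c2cc(OC)cc(OCc3ccc(OC)cc3)c2C(=[N+]=[N-])c2cc(OC)cc(OC)c2)cc1 | intermediate
25 | (2S,3S,2'R,3'S) bromide, ring A trans, ring B cis | COc1ccc([C@H]2Oc3ccc(Br)cc3[C@@H]2c2cc(OC)cc3c2[C@H](c2cc(OC)cc(OC)c2)[C@H](c2ccc(OC)cc2)O3)cc1 | intermediate
26 | (2S,3S,2'S,3'S) bromide, both rings trans | COc1ccc([C@H]2Oc3ccc(Br)cc3[C@@H]2c2cc(OC)cc3c2[C@H](c2cc(OC)cc(OC)c2)[C@@H](c2ccc(OC)cc2)O3)cc1 | intermediate
27 | 3,5-dimethoxystyrene | C=Cc1cc(OC)cc(OC)c1 | intermediate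
28 | heptamethyl ether of trans-diptoindonesin B | COc1ccc([C@H]2Oc3ccc(/C=C/c4cc(OC)cc(OC)c4)cc3[C@@H]2c2cc(OC)cc3c2[C@H](c2cc(OC)cc(OC)c2)[C@@H](c2ccc(OC)cc2)O3)cc1 | intermediate
29 | trans-diptoindonesin B | Oc1ccc([C@H]2Oc3ccc(/C=C/c4cc(O)cc(O)c4)cc3[C@@H]2c2cc(O)cc3c2[C@H](c2cc(O)cc(O)c2)[C@@H](c2ccc(O)cc2)O3)cc1 | target

Total step count: 19. Longest linear sequence: 16 (steps 1 to 9, 12 to 16, 18 and 19).

Steps most likely to fail

Step 12. The triple bond is disubstituted and flanked by the branched C3 and by the aroyl group. The [4+2] addition may therefore be outrun by thermal or protic decay of the diene, and long heating invites a prototropic shift of C3–H along the ynone.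
- The fallback sets out from 10 and comes back at 22. It postpones the aryl ketone so that a smaller, more electrophilic dienophile meets the diene.
- Acetylide 12 is formylated with DMF (inverse quench into aq KH2PO4) to the ring A propynal F1.
- F1 and 18 should combine well below 110 °C and aromatise in the same way to the ring A salicylaldehyde F2.
- Etherification with 4 and Cs2CO3 gives the 4-methoxybenzyl ether F3.
- 3,5-Dimethoxyphenylmagnesium bromide adds to the aldehyde to give the diarylcarbinol F4, and MnO2 oxidation delivers 22.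

Step 14. Both ortho substituents of the central ring stand over the two faces of the twisted C3' carbonyl. Condensation may therefore stall, and long heating favours azine formation.
- The fallback sets out from 21 and comes back at 26. It also bypasses steps 13, 15 and 16, so it equally answers poor site or facial selectivity of the carbene insertion.
- Ring B is closed by a formal [4+1] annulation of an ortho-quinone methide with a sulfonium ylide.
- NaBH4 reduces 21 to the ortho-hydroxybenzhydrol F5, and sodium p-toluenesulfinate in aqueous formic acid turns it into the benzylic sulfone F6.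
- Cs2CO3 expels sulfinate from F6 to the quinone methide. It also deprotonates (4-methoxybenzyl)dimethylsulfonium tetrafluoroborate F7, which is made from 4, Me2S and NaBF4.
- Conjugate addition of the ylide to C3' and displacement of Me2S by the phenoxide give the trans ring directly.
- C3' is then controlled only by the neighbouring ring A, so the two trans diastereomers may have to be separated.

Step 19. Sevenfold ether cleavage needs a large excess of a strong Lewis acid. The material may be eroded in three ways: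
- heterolysis of C2–O1 or C2'–O1' followed by Friedel–Crafts capture by a resorcinol ring;
- cationic oligomerisation at the electron-rich stilbene;
- incomplete cleavage.

The fallback sets out from 26 and comes back at 29. It cleaves the ethers before the olefin exists and makes the end game basic.
- BBr3 converts 26 into the pentaphenol bromide F8, and Ac2O in pyridine gives the pentaacetate F9.
- A Heck reaction with purchasable 3,5-diacetoxystyrene under the conditions of step 18 gives the heptaacetate F10.
- K2CO3 in MeOH removes the acetates to give 29.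

Further compounds
F1 | step 12 | 3-[(2S,3S)-5-bromo-2-(4-methoxyphenyl)-2,3-dihydro-1-benzofuran-3-yl]prop-2-ynal | COc1ccc([C@H]2Oc3ccc(Br)cc3[C@@H]2C#CC=O)cc1
F2 | step 12 | 2-[(2S,3S)-5-bromo-2-(4-methoxyphenyl)-2,3-dihydro-1-benzofuran-3-yl]-6-hydroxy-4-methoxybenzaldehyde | COc1ccc([C@H]2Oc3ccc(Br)cc3[C@@H]2c2cc(OC)cc(O)c2C=O)cc1
F3 | step 12 | 2-[(2S,3S)-5-bromo-2-(4-methoxyphenyl)-2,3-dihydro-1-benzofuran-3-yl]-4-methoxy-6-(4-methoxybenzyloxy)benzaldehyde | COc1ccc([C@H]2Oc3ccc(Br)cc3[C@@H]2c2cc(OC)cc(OCc3ccc(OC)cc3)c2C=O)cc1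
F4 | step 12 | {2-[(2S,3S)-5-bromo-2-(4-methoxyphenyl)-2,3-dihydro-1-benzofuran-3-yl]-4-methoxy-6-(4-methoxybenzyloxy)phenyl}(3,5-dimethoxyphenyl)methanol (carbinol epimers) | COc1ccc([C@H]2Oc3ccc(Br)cc3[C@@H]2c2cc(OC)cc(OCc3ccc(OC)cc3)c2C(O)c2cc(OC)cc(OC)c2)cc1
F5 | step 14 | 3-[(2S,3S)-5-bromo-2-(4-methoxyphenyl)-2,3-dihydro-1-benzofuran-3-yl]-2-[(3,5-dimethoxyphenyl)(hydroxy)methyl]-5-methoxyphenol (carbinol epimers) | COc1ccc([C@H]2Oc3ccc(Br)cc3[C@@H]2c2cc(OC)cc(O)c2C(O)c2cc(OC)cc(OC)c2)cc1
F6 | step 14 | 3-[(2S,3S)-5-bromo-2-(4-methoxyphenyl)-2,3-dihydro-1-benzofuran-3-yl]-2-[(3,5-dimethoxyphenyl)(4-methylphenylsulfonyl)methyl]-5-methoxyphenol (sulfone carbon epimers) | COc1ccc([C@H]2Oc3ccc(Br)cc3[C@@H]2c2cc(OC)cc(O)c2C(c2cc(OC)cc(OC)c2)S(=O)(=O)c2ccc(C)cc2)cc1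
F7 | step 14 | (4-methoxybenzyl)dimethylsulfonium tetrafluoroborate | COc1ccc(C[S+](C)C)cc1.F[B-](F)(F)F
F8 | step 19 | pentaphenol of 26 (2S,3S,2'S,3'S) | Oc1ccc([C@H]2Oc3ccc(Br)cc3[C@@H]2c2cc(O)cc3c2[C@H](c2cc(O)cc(O)c2)[C@@H](c2ccc(O)cc2)O3)cc1
F9 | step 19 | pentaacetate of F8 | CC(=O)Oc1ccc([C@H]2Oc3ccc(Br)cc3[C@@H]2c2cc(OC(C)=O)cc3c2[C@H](c2cc(OC(C)=O)cc(OC(C)=O)c2)[C@@H](c2ccc(OC(C)=O)cc2)O3)cc1
F10 | step 19 | heptaacetate of trans-diptoindonesin B | CC(=O)Oc1ccc([C@H]2Oc3ccc(/C=C/c4cc(OC(C)=O)cc(OC(C)=O)c4)cc3[C@@H]2c2cc(OC(C)=O)cc3c2[C@H](c2cc(OC(C)=O)cc(OC(C)=O)c2)[C@@H](c2ccc(OC(C)=O)cc2)O3)cc1
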